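The cyclopentane is cut at C2–C3 and C4–C5 (spiro[4.5]decane locants). The oxygen-bearing carbon C1 lies between the spiro atom C5 and C2: as a ketone with a temporary ester on C2, it makes C5 and C2 the γ- and α-carbons of a β-keto ester dianion on a preformed cyclohexene ring. In one pot, C5 is alkylated by the chloride end of an isoprene-derived chloro carbonate, anti to the C10 methyl, and zerovalent palladium then closes C2 onto C3, which releases the isopropenyl group. C10 is set by amine catalysis; C5 and C9 follow by substrate control, C3 and C1 by reagent control.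

Key step: step 7

Remarks:
- Locants C1–C10 are those of the spiro[4.5]decane core of the target: C1 CH–O, C3 CH–isopropenyl, C5 spiro atom, C6 C–CH3 of the enone, C8 C=O, C9 CH–OAc, C10 CH–CH3.
- Compounds 1, 4 and 5 are taken as commercial.
- C5 in 6–11 and C2 in 13 are enolisable and are drawn as the expected trans isomers.
- The CIP label of C10 changes from S to R in step 12 only because the priorities change.

Step 1
Reactants: 1 2-methyl-2-vinyloxirane
Product: 2 (2E)-4-chloro-2-methylbut-2-en-1-ol
Conditions: TiCl4, CH2Cl2, −78 °C; then H2O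
Reagents that add atoms: titanium tetrachloride Cl[Ti](Cl)(Cl)Cl
Why: Lewis-acid-mediated SN2′ opening of the vinyl epoxide delivers chloride to the vinyl terminus and should give the (E)-trisubstituted 1,4-chlorohydrin.

Step 2
Reactants: 2 (2E)-4-chloro-2-methylbut-2-en-1-ol
Product: 3 tert-butyl (2E)-4-chloro-2-methylbut-2-en-1-yl carbonate
Conditions: Boc2O, DMAP (cat.), CH2Cl2, 0 °C to rt
Reagents that add atoms: di-tert-butyl dicarbonate CC(C)(C)OC(=O)OC(=O)OC(C)(C)C
Why: DMAP-catalysed O-acylation of the primary allylic alcohol; the tert-butyl carbonate should resist the dianion of step 7 yet ionise readily with zerovalent palladium.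

Step 3
Reactants: 4 allyl acetoacetate; 5 (3E)-pent-3-en-2-one
Product: 7 allyl (1R,6S)-2,6-dimethyl-4-oxocyclohex-2-ene-1-carboxylate, via Michael adduct 6 (not isolated)
Conditions: 9-amino(9-deoxy)epi-quinidine (20 mol %), CF3CO2H (40 mol %), THF, rt; then pyrrolidine, AcOH, toluene, 60 °C
Reagents that add atoms: none
Why: Iminium-activated asymmetric Michael addition of the β-keto ester sets the methyl-bearing stereocentre (later C10) by catalyst control (the epi-quinine amine is used if the sense is opposite), and pyrrolidinium acetate then closes the ring by intramolecular aldol condensation (Robinson-type annulation, Hagemann ester pattern).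

Step 4
Reactants: 7 allyl (1R,6S)-2,6-dimethyl-4-oxocyclohex-2-ene-1-carboxylate
Product: 8 allyl (8R,9S)-7,9-dimethyl-1,4-dioxaspiro[4.5]dec-6-ene-8-carboxylate
Conditions: TMSOCH2CH2OTMS, TMSOTf (5 mol %), CH2Cl2, −78 °C; pyridine quench
Reagents that add atoms: 1,2-bis(trimethylsilyloxy)ethane C[Si](C)(C)OCCO[Si](C)(C)C
Why: Noyori ketalisation under kinetic control masks the only ketone without moving the C6=C7 double bond, so that C5–H later is the only γ-hydrogen and C7 is no longer a nucleophilic site.

Step 5
Reactants: 8 allyl (8R,9S)-7,9-dimethyl-1,4-dioxaspiro[4.5]dec-6-ene-8-carboxylate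
Product: 9 (8R,9S)-7,9-dimethyl-1,4-dioxaspiro[4.5]dec-6-ene-8-carboxylic acid
Conditions: Pd(PPh3)4 (2 mol %), morpholine, THF, rt
Reagents that add atoms: none
Why: Tsuji–Trost deallylation (zerovalent palladium ionises the allyl ester, morpholine traps the allyl unit) frees the acid under neutral conditions, so the β,γ-double bond should stay in place.

Step 6
Reactants: 9 (8R,9S)-7,9-dimethyl-1,4-dioxaspiro[4.5]dec-6-ene-8-carboxylic acid
Product: 11 methyl 3-[(8R,9S)-7,9-dimethyl-1,4-dioxaspiro[4.5]dec-6-en-8-yl]-3-oxopropanoate, via acyl imidazolide 10 (not isolated)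
Conditions: CDI, THF, rt; then Mg(O2CCH2CO2Me)2, THF, rt to 40 °C; cold dilute HCl work-up
Reagents that add atoms: magnesium bis(methyl malonate) [Mg+2].[O-]C(=O)CC(=O)OC.[O-]C(=O)CC(=O)OC; 1,1'-carbonyldiimidazole O=C(n1ccnc1)n1ccnc1 (its imidazole stays only in 10)
Why: Masamune–Brooks homologation: the acyl imidazolide is C-acylated by the magnesium malonate chelate and the acylmalonate loses CO2 on work-up, under near-neutral conditions that spare the ketal and the double-bond position.

Step 7
Reactants: 11 methyl 3-[(8R,9S)-7,9-dimethyl-1,4-dioxaspiro[4.5]dec-6-en-8-yl]-3-oxopropanoate; 3 tert-butyl (2E)-4-chloro-2-methylbut-2-en-1-yl carbonate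
Product: 13 methyl (2S,3R,5S,10S)-8,8-(ethylenedioxy)-6,10-dimethyl-1-oxo-3-(prop-1-en-2-yl)spiro[4.5]dec-6-ene-2-carboxylate, via C5-alkylated allylic carbonate 12 (not isolated)
Conditions: LiN(i-Pr)2 (2.1 equiv), THF, −78 to 0 °C; 3, −78 to 0 °C; then Pd2(dba)3·CHCl3 (2.5 mol %), DACH-phenyl Trost ligand (7.5 mol %, enantiomer giving the drawn C3 configuration), 0 to 40 °C; H2O work-up
Reagents that add atoms: none
Why: LiN(i-Pr)2 removes first a C2–H and then the allylic C5–H of 11, and the dianion reacts only at its more basic γ-carbon C5 (Huckin–Weiler γ-alkylation) by SN2 at the allylic chloride of 3, leaving the hindered tert-butyl carbonate intact, to give 12 as its C2 enolate with the C4–C5 bond in place. Zerovalent palladium then ionises the allylic carbonate (CO2 and tert-butoxide leave) and the enolate carbon C2 attacks the internal terminus C3 of the 2-methylallyl complex, which forms C2–C3 and turns the former CH2O carbon into the CH2 of the isopropenyl group. The closest known chemistry is the Tsuji cyclopentanone annulation (γ-alkylation of a β-keto ester dianion with a 4-oxybut-2-enyl halide, then palladium-catalysed cyclisation to a 2-carbomethoxy-3-vinylcyclopentanone) and the Trost–Runge oxygen-to-carbon allyl shift. The first bond is intermolecular; the cyclopentane closes 5-(enolexo)-exo-trig on the allyl terminus, favoured over the 7-endo mode by ring size, and any O-allylated enol ether should re-ionise under the same catalyst. C5 is set by the substrate (A(1,3) strain in the exocyclic enolate puts the C10 methyl pseudoaxial, so C4 enters anti to it), C3 is set in the ring closure by the ligand because the two faces of the allyl complex interconvert through the unsubstituted CH2 terminus, and C2 settles trans to the isopropenyl group and is removed in step 8. The step needs γ- over α-alkylation (secured by the dianion), chloride over carbonate (leaving-group and steric difference), carbon over oxygen and five- over seven-membered closure (reversibility and ring size), and the C3 face (ligand; the matched ligand enantiomer is not predicted here and is read from one pair of trial runs).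

Step 8
Reactants: 13 methyl (2S,3R,5S,10S)-8,8-(ethylenedioxy)-6,10-dimethyl-1-oxo-3-(prop-1-en-2-yl)spiro[4.5]dec-6-ene-2-carboxylate
Product: 14 (3R,5S,10S)-8,8-(ethylenedioxy)-6,10-dimethyl-3-(prop-1-en-2-yl)spiro[4.5]dec-6-en-1-one
Conditions: LiCl, H2O, DMSO, 130 °C
Reagents that add atoms: none
Why: Krapcho dealkoxycarbonylation (chloride attacks the ester methyl, the β-keto carboxylate loses CO2, water protonates the enolate) is neutral, spares ketal and alkenes, and leaves C3, which carries no acidic hydrogen, unchanged.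

Step 9
Reactants: 14 (3R,5S,10S)-8,8-(ethylenedioxy)-6,10-dimethyl-3-(prop-1-en-2-yl)spiro[4.5]dec-6-en-1-one
Product: 15 (1S,3R,5S,10S)-8,8-(ethylenedioxy)-6,10-dimethyl-3-(prop-1-en-2-yl)spiro[4.5]dec-6-en-1-ol
Conditions: (R)-Me-CBS oxazaborolidine (0.5 equiv), catecholborane, toluene, −78 °C; then MeOH, aq. NaOH
Reagents that add atoms: none
Why: Corey–Bakshi–Shibata reduction: the oxazaborolidine distinguishes the quaternary C5 from the CH2 at C2 and should deliver hydride to the face that gives the (1S)-alcohol by reagent control, while catecholborane at −78 °C leaves the 1,1-disubstituted alkene alone.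

Step 10
Reactants: 15 (1S,3R,5S,10S)-8,8-(ethylenedioxy)-6,10-dimethyl-3-(prop-1-en-2-yl)spiro[4.5]dec-6-en-1-ol
Product: 16 (1S,3R,5S,10S)-8,8-(ethylenedioxy)-6,10-dimethyl-3-(prop-1-en-2-yl)spiro[4.5]dec-6-en-1-yl 3-methylbut-2-enoate
Conditions: 3-methylbut-2-enoyl chloride, pyridine, DMAP (0.2 equiv), CH2Cl2, 0 °C to rt
Reagents that add atoms: 3-methylbut-2-enoyl chloride CC(C)=CC(Cl)=O
Why: DMAP-catalysed acylation of the hindered secondary alcohol with the acid chloride, with the weak base pyridine chosen to limit deconjugation of the senecioate through the vinylketene.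

Step 11
Reactants: 16 (1S,3R,5S,10S)-8,8-(ethylenedioxy)-6,10-dimethyl-3-(prop-1-en-2-yl)spiro[4.5]dec-6-en-1-yl 3-methylbut-2-enoate
Product: 17 (1S,3R,5S,10S)-6,10-dimethyl-8-oxo-3-(prop-1-en-2-yl)spiro[4.5]dec-6-en-1-yl 3-methylbut-2-enoate
Conditions: 1 M HCl, THF, 0 °C to rt
Reagents that add atoms: water O
Why: Acid hydrolysis of the allylic dioxolane is fast under mild conditions and returns the conjugated enone directly because the double bond was kept at C6=C7; the isopropenyl group and the ester should survive cold dilute acid.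

Step 12
Reactants: 17 (1S,3R,5S,10S)-6,10-dimethyl-8-oxo-3-(prop-1-en-2-yl)spiro[4.5]dec-6-en-1-yl 3-methylbut-2-enoate
Product: 18 (1S,3R,5S,9S,10R)-9-acetoxy-6,10-dimethyl-8-oxo-3-(prop-1-en-2-yl)spiro[4.5]dec-6-en-1-yl 3-methylbut-2-enoate
Conditions: Mn(OAc)3·2H2O (3 equiv), benzene, reflux (Dean–Stark)
Reagents that add atoms: manganese triacetate [Mn+3].CC(=O)[O-].CC(=O)[O-].CC(=O)[O-]
Why: α′-Acetoxylation of an enone with Mn(OAc)3: the enolate of trivalent manganese forms on the α′ side (C9) and acetate should enter anti to the adjacent C10 methyl, giving the trans (9S) isomer, which is also the more stable one.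

Compound list
1 | 2-methyl-2-vinyloxirane (isoprene monoxide, racemic) | CC1(C=C)CO1 | starting material
2 | (2E)-4-chloro-2-methylbut-2-en-1-ol | OC/C(C)=C/CCl | intermediate
3 | tert-butyl (2E)-4-chloro-2-methylbut-2-en-1-yl carbonate | CC(C)(C)OC(=O)OC/C(C)=C/CCl | intermediate
4 | allyl acetoacetate (prop-2-en-1-yl 3-oxobutanoate) | C=CCOC(=O)CC(C)=O | starting material
5 | (3E)-pent-3-en-2-one | C/C=C/C(C)=O | starting material
6 | allyl (3S)-2-acetyl-3-methyl-5-oxohexanoate (C2 epimers) | C=CCOC(=O)C(C(C)=O)[C@@H](C)CC(C)=O | intermediate (not isolated)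
7 | allyl (1R,6S)-2,6-dimethyl-4-oxocyclohex-2-ene-1-carboxylate | C=CCOC(=O)[C@H]1C(C)=CC(=O)C[C@@H]1C | intermediate
8 | allyl (8R,9S)-7,9-dimethyl-1,4-dioxaspiro[4.5]dec-6-ene-8-carboxylate | C=CCOC(=O)[C@H]1C(C)=CC2(OCCO2)C[C@@H]1C | intermediate
9 | (8R,9S)-7,9-dimethyl-1,4-dioxaspiro[4.5]dec-6-ene-8-carboxylic acid | OC(=O)[C@H]1C(C)=CC2(OCCO2)C[C@@H]1C | intermediate
10 | [(8R,9S)-7,9-dimethyl-1,4-dioxaspiro[4.5]dec-6-en-8-yl](1H-imidazol-1-yl)methanone | O=C(n1ccnc1)[C@H]2C(C)=CC3(OCCO3)C[C@@H]2C | intermediate (not isolated)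
11 | methyl 3-[(8R,9S)-7,9-dimethyl-1,4-dioxaspiro[4.5]dec-6-en-8-yl]-3-oxopropanoate | COC(=O)CC(=O)[C@H]1C(C)=CC2(OCCO2)C[C@@H]1C | intermediate
12 | methyl 3-[(8S,9S)-8-[(2E)-4-(tert-butoxycarbonyloxy)-3-methylbut-2-en-1-yl]-7,9-dimethyl-1,4-dioxaspiro[4.5]dec-6-en-8-yl]-3-oxopropanoate | COC(=O)CC(=O)[C@]1(C/C=C(\C)COC(=O)OC(C)(C)C)C(C)=CC2(OCCO2)C[C@@H]1C | intermediate (not isolated)
13 | methyl (2S,3R,5S,10S)-8,8-(ethylenedioxy)-6,10-dimethyl-1-oxo-3-(prop-1-en-2-yl)spiro[4.5]dec-6-ene-2-carboxylate | C=C(C)[C@H]1[C@H](C(=O)OC)C(=O)[C@]2(C1)C(C)=CC3(OCCO3)C[C@@H]2C | intermediate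
14 | (3R,5S,10S)-8,8-(ethylenedioxy)-6,10-dimethyl-3-(prop-1-en-2-yl)spiro[4.5]dec-6-en-1-one | C=C(C)[C@H]1CC(=O)[C@]2(C1)C(C)=CC3(OCCO3)C[C@@H]2C | intermediate
15 | (1S,3R,5S,10S)-8,8-(ethylenedioxy)-6,10-dimethyl-3-(prop-1-en-2-yl)spiro[4.5]dec-6-en-1-ol | C=C(C)[C@H]1C[C@H](O)[C@]2(C1)C(C)=CC3(OCCO3)C[C@@H]2C | intermediate
16 | (1S,3R,5S,10S)-8,8-(ethylenedioxy)-6,10-dimethyl-3-(prop-1-en-2-yl)spiro[4.5]dec-6-en-1-yl 3-methylbut-2-enoate | C=C(C)[C@H]1C[C@H](OC(=O)C=C(C)C)[C@]2(C1)C(C)=CC3(OCCO3)C[C@@H]2C | intermediate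
17 | (1S,3R,5S,10S)-6,10-dimethyl-8-oxo-3-(prop-1-en-2-yl)spiro[4.5]dec-6-en-1-yl 3-methylbut-2-enoate | C=C(C)[C@H]1C[C@H](OC(=O)C=C(C)C)[C@]2(C1)C(C)=CC(=O)C[C@@H]2C | intermediate
18 | (1S,3R,5S,9S,10R)-9-acetoxy-6,10-dimethyl-8-oxo-3-(prop-1-en-2-yl)spiro[4.5]dec-6-en-1-yl 3-methylbut-2-enoate | C=C(C)[C@H]1C[C@H](OC(=O)C=C(C)C)[C@]2(C1)C(C)=CC(=O)[C@@H](OC(C)=O)[C@@H]2C | target

Total step count: 12.
Longest linear sequence: 10 steps (steps 3–12, from 4 and 5); the electrophile branch (steps 1–2) joins at step 7.

Steps most likely to fail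

Step 7 (key step). The dianion may attack the carbonate, the second closure may go through oxygen or to the seven-membered ring, or the ligand may control the C3 face only weakly. The fallback runs the two bond formations as separate, known operations; it sets out from 11 and returns at 13. Compound 11 is converted into its dianion as before and alkylated at C5 with 1-bromo-3-methylbut-2-ene to give the C5-prenyl β-keto ester F1. Mn(OAc)3·2H2O and Cu(OAc)2·H2O in EtOH then oxidise F1 to its C2 radical, which should close 5-exo onto C3 of the prenyl double bond. Divalent copper oxidises the resulting tertiary radical to the isopropenyl group (Snider oxidative radical cyclisation), giving 13. C3 epimers, if formed, are separated at 14.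

Step 3. Enantioselectivity may be low because the uncatalysed Michael addition to the aliphatic enone competes and the adduct can revert. The fallback replaces catalysis by resolution; it sets out from 4 and 5 and returns at 9. Pyrrolidine and AcOH alone give the racemic Michael adduct F2, which cyclises in the same pot to the racemic enone ester F3. Steps 4 and 5 applied unchanged give the racemic ketal ester F4 and the racemic acid F5. F5 is resolved by crystallisation of its 1-phenylethylammonium salt F6 (made with the amine enantiomer for which the salt of 9 is the less soluble one), and cold dilute acid frees 9.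

Step 9. The ketone is neopentyl and flanked by two methyl-bearing carbons, so reduction may be slow and the oxazaborolidine may not override the substrate. The fallback replaces face control by inversion; it sets out from 14 and returns at 16. Compound 14 is reduced with the hydride that reacts cleanly under substrate control (NaBH4 in MeOH, or LiBH(s-Bu)3). If this gives the (1R)-alcohol F7, Mitsunobu esterification of F7 with 3-methylbut-2-enoic acid (PPh3, diisopropyl azodicarboxylate) inverts C1 and gives 16 directly.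

Further compounds
F1 | step 7 | methyl 3-[(8S,9S)-7,9-dimethyl-8-(3-methylbut-2-en-1-yl)-1,4-dioxaspiro[4.5]dec-6-en-8-yl]-3-oxopropanoate | COC(=O)CC(=O)[C@]1(CC=C(C)C)C(C)=CC2(OCCO2)C[C@@H]1C
F2 | step 3 | racemic allyl 2-acetyl-3-methyl-5-oxohexanoate (not isolated) | C=CCOC(=O)C(C(C)=O)C(C)CC(C)=O
F3 | step 3 | racemic trans allyl 2,6-dimethyl-4-oxocyclohex-2-ene-1-carboxylate | C=CCOC(=O)C1C(C)=CC(=O)CC1C
F4 | step 3 | racemic trans allyl 7,9-dimethyl-1,4-dioxaspiro[4.5]dec-6-ene-8-carboxylate | C=CCOC(=O)C1C(C)=CC2(OCCO2)CC1C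
F5 | step 3 | racemic trans 7,9-dimethyl-1,4-dioxaspiro[4.5]dec-6-ene-8-carboxylic acid | OC(=O)C1C(C)=CC2(OCCO2)CC1C
F6 | step 3 | 1-phenylethylammonium (8R,9S)-7,9-dimethyl-1,4-dioxaspiro[4.5]dec-6-ene-8-carboxylate (enantiopure amine, drawn without its configuration) | CC([NH3+])c1ccccc1.[O-]C(=O)[C@H]1C(C)=CC2(OCCO2)C[C@@H]1C
F7 | step 9 | (1R,3R,5S,10S)-8,8-(ethylenedioxy)-6,10-dimethyl-3-(prop-1-en-2-yl)spiro[4.5]dec-6-en-1-ol | C=C(C)[C@H]1C[C@@H](O)[C@]2(C1)C(C)=CC3(OCCO3)C[C@@H]2C
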